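## Retrosynthetic overview

Eremophilane numbering is used: ring A = C1–C5 + C10, ring B = C5–C10, C14 on C5, C15 on C4, isopropenyl C11–C13 on C7.

1. The two esters come last (C9 first, C3 angelate last, C3 silyl-protected in between). The C9–OH and the 10α-H come from a Δ9(10)-8-one by Li/NH3 reductive silylation and Rubottom oxidation, the isopropenyl group from acetone at C7, and the C8 carbonyl from allylic oxidation of a Δ9(10) olefin.
2. Key disconnection C4–C5: ring A is closed by a Claisen rearrangement of the bicyclic allyl vinyl ether C4=C3–O–C9–C10=C5 (a temporary pyran ring made of O, C3, C2, C1, C10, C9). This gives the C3 ketone, the quaternary C5, C4 and the C9=C10 olefin at once.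
3. Enabling feature: with a C9=C10 double bond, the unit O=C3–C4–C5–C10=C9 spanning rings A and B is a γ,δ-unsaturated ketone. Its allylic terminus C9 is the ring B carbon that carries oxygen in the target, and C3 and C10 are already tied by C2–C1, so one oxygen atom can sit first on C9 and end as the C3 carbonyl oxygen.
4. Stereochemistry flows from one CBS reduction (C9) to C5 (1,3-chirality transfer) and C4 (enol ether geometry), then to C3, C10, C9 and C7 by substrate control.
5. Ring order: ring B is bought (Hagemann's ester), the temporary oxacycle is made in step 5 and traded for ring A in step 6.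

Key step: step 6

Assumption: angelic acid and (E)-3-methylpent-2-enoic acid are bought as single geometric isomers, and Hagemann's ester as the racemate (its stereocentre is lost in step 3).

## Route

Step 1
Reactants: 1 pent-3-yn-1-ol
Product: 2 5-iodopent-2-yne
Conditions: PPh3, I2, imidazole, CH2Cl2, 0 °C → rt
Reagents that add atoms: iodine, II
Why: Appel-type iodination of the primary alcohol, to which the internal alkyne is inert.

Step 2
Reactants: 3 Hagemann's ester (ethyl 2-methyl-4-oxocyclohex-2-ene-1-carboxylate, racemic); 2 5-iodopent-2-yne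
Product: 4 ethyl 2-methyl-4-oxo-3-(pent-3-yn-1-yl)cyclohex-2-ene-1-carboxylate (racemic)
Conditions: NaOEt, EtOH, reflux
Reagents that add atoms: none
Why: Classical alkylation of the Hagemann's ester anion (a vinylogous β-keto ester enolate), which takes primary halides at C-3 next to the ketone, so the side chain (C1–C4, C15) is fixed on the future C10.

Step 3
Reactants: 4 alkylated Hagemann's ester
Product: 6 3-methyl-2-(pent-3-yn-1-yl)cyclohex-2-en-1-one, via keto acid 5 (not isolated)
Conditions: KOH, EtOH/H2O, reflux; then aq. HCl, reflux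
Reagents that add atoms: none
Why: Saponification and decarboxylation of the vinylogous β-keto acid, the standard second half of the Hagemann's ester route to 2-alkyl-3-methylcyclohexenones, leaves ring B with the C5 methyl, the C9 carbonyl and the C10 side chain.

Step 4
Reactants: 6 3-methyl-2-(pent-3-yn-1-yl)cyclohex-2-en-1-one
Product: 7 (R)-3-methyl-2-(pent-3-yn-1-yl)cyclohex-2-en-1-ol
Conditions: (S)-Me-CBS oxazaborolidine (20 mol %), catecholborane, toluene, −78 °C; aq. NaOH work-up
Reagents that add atoms: none
Why: Corey–Bakshi–Shibata reduction in which the ring CH2 is the small and the substituted alkenyl carbon the large flank, so the (S)-catalyst should give the (R)-alcohol (C9–O on the α-face), and catecholborane at low temperature reduces 1,2 without touching the alkyne.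

Step 5
Reactants: 7 (R)-3-methyl-2-(pent-3-yn-1-yl)cyclohex-2-en-1-ol
Product: 8 (2E,8aR)-2-ethylidene-5-methyl-3,4,6,7,8,8a-hexahydro-2H-chromene
Conditions: La[N(SiMe3)2]3 (5 mol %), toluene, 90 °C; filtered through basic Al2O3
Reagents that add atoms: none
Why: Lanthanide-amide-catalysed intramolecular hydroalkoxylation of an alkynyl alcohol (6-exo-dig), in which syn insertion of the alkyne into the La–O bond and protonolysis should give the (E)-exocyclic enol ether (C15 trans to the ring oxygen) while C9 keeps its configuration.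

Step 6
Reactants: 8 (2E,8aR)-2-ethylidene-5-methyl-3,4,6,7,8,8a-hexahydro-2H-chromene
Product: 9 (1R,8aR)-1,8a-dimethyl-3,4,6,7,8,8a-hexahydronaphthalen-2(1H)-one (4β,5β-dimethyl-11,12,13-trinoreremophil-9-en-3-one)
Conditions: decalin (degassed), BHT (cat.), base-washed sealed tube, 200 °C
Reagents that add atoms: none
Why: Proposed new method: thermal [3,3]-sigmatropic (Claisen) rearrangement of the allyl vinyl ether C4=C3–O–C9–C10=C5, whose central atoms C3 and C10 are tied by the C2–C1 bridge, so that the shift can only run through a bridged boat; the closest known reactions are the aliphatic Claisen rearrangement itself, the boat-mode Claisen ring contractions of lactone ketene acetals and, for the same bridging, the degenerate Cope rearrangement of 1,4-dimethylenecyclohexane, and here the new C=O bond drives the step. Ring A is closed by the C4–C5 bond in a concerted pericyclic closure that trades the six-membered oxacycle for the carbocycle (C9–O breaks as C4–C5 forms). The quaternary C5 is set by suprafacial 1,3-chirality transfer: C4 arrives on the ring B face that the C9 oxygen leaves, so the (R)-carbinol gives the 5β-methyl centre. C4 is set by the enol ether geometry: in the enforced boat the E isomer places C15 on the side of C14, which gives the cis-4β,5β-dimethyl ketone. The step needs the concerted path to win over ionisation of the allylic C9–O bond, 1,3-shift and E/Z scrambling, which the neutral, acid-free, radical-inhibited medium should secure, and since no base is present the C4 centre next to the new ketone is not equilibrated.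

Step 7
Reactants: 9 (1R,8aR)-1,8a-dimethyl-3,4,6,7,8,8a-hexahydronaphthalen-2(1H)-one
Product: 10 (1R,2R,8aR)-1,8a-dimethyl-1,2,3,4,6,7,8,8a-octahydronaphthalen-2-ol (3α-hydroxy-11,12,13-trinoreremophil-9-ene)
Conditions: Li, NH3(l)/THF, MeOH, −78 °C (ketone added to the metal solution); NH4Cl
Reagents that add atoms: none
Why: Dissolving-metal reduction of the hindered ketone gives the thermodynamically favoured equatorial 3α-alcohol, because the axial epimer would be 1,3-diaxial to the C5 methyl group, and fast reduction under inverse addition leaves C4 and the isolated trisubstituted olefin untouched.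

Step 8
Reactants: 10 3α-alcohol
Product: 11 tert-butyl{[(1R,2R,8aR)-1,8a-dimethyl-1,2,3,4,6,7,8,8a-octahydronaphthalen-2-yl]oxy}dimethylsilane
Conditions: TBSCl, imidazole, DMF, 40 °C
Reagents that add atoms: tert-butyldimethylsilyl chloride, CC(C)(C)[Si](C)(C)Cl
Why: Standard silylation of the secondary alcohol, needed to tell the C3 oxygen from the C9 oxygen that comes later.

Step 9
Reactants: 11 silyl ether
Product: 12 (4aR,5R,6R)-6-[(tert-butyldimethylsilyl)oxy]-4a,5-dimethyl-4,4a,5,6,7,8-hexahydronaphthalen-2(3H)-one (Δ9(10)-8-one)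
Conditions: Rh2(cap)4 (dirhodium tetrakis(caprolactamate), 1 mol %), t-BuOOH (70 % aq.), K2CO3 (cat.), CH2Cl2, rt
Reagents that add atoms: tert-butyl hydroperoxide, CC(C)(C)OO
Why: Catalytic allylic C–H oxidation as used for Δ5-steroids to 7-ketones, in which hydrogen abstraction at C8 (the CH2 next to the olefinic CH) gives the more substituted allyl radical and the ketone ends at C8 in conjugation with C9=C10.

Step 10
Reactants: 12 Δ9(10)-8-one
Product: 16 (4aR,5R,6R)-6-[(tert-butyldimethylsilyl)oxy]-4a,5-dimethyl-3-(propan-2-ylidene)-4,4a,5,6,7,8-hexahydronaphthalen-2(3H)-one, via lithium enolate 13 (not isolated), via aldol adduct 14 (not isolated), via mesylate 15 (not isolated)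
Conditions: LiN(i-Pr)2, THF, −78 °C; acetone, −78 °C; aq. NH4Cl; then MsCl, Et3N, CH2Cl2, 0 °C → rt
Reagents that add atoms: acetone, CC(C)=O
Why: Kinetic α′-deprotonation of the enone at C7, aldol addition to acetone and E1cB loss of the mesylate give the conjugated isopropylidene ketone, so all three isopropenyl carbons enter regioselectively at C7 and any stereochemistry at C7 is erased.

Step 11
Reactants: 16 isopropylidene dienone
Product: 18 (3S,4aR,5R,6R)-6-[(tert-butyldimethylsilyl)oxy]-4a,5-dimethyl-3-(prop-1-en-2-yl)-4,4a,5,6,7,8-hexahydronaphthalen-2(3H)-one, via lithium dienolate 17 (not isolated)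
Conditions: LiN(i-Pr)2, THF/DMPU, −78 °C; then AcOH, −78 °C
Reagents that add atoms: none
Why: Deconjugative protonation (as in pulegone to isopulegone), in which deprotonation of the methyl group syn to the carbonyl gives the extended dienolate that is protonated kinetically at its α-carbon C7 from the axial β-face, giving the equatorial 7α-isopropenyl group, the epimer that is also thermodynamically preferred.

Step 12
Reactants: 18 isopropenyl enone
Product: 20 3α-(tert-butyldimethylsilyloxy)-8-(trimethylsilyloxy)-10αH-eremophila-8,11-diene, via lithium enolate 19 (not isolated)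
Conditions: Li (2.2 equiv), t-BuOH (1 equiv), NH3(l)/THF, −78 °C; NH3 evaporated; then Me3SiCl, Et3N, THF, 0 °C
Reagents that add atoms: chlorotrimethylsilane, C[Si](C)(C)Cl
Why: Stork reductive silylation, in which Birch-type reduction of the enone protonates C10 axially to give the trans-decalin (10α-H), the C8 enolate is trapped as the Δ8(9) silyl enol ether without equilibration, and the isolated isopropenyl group is not reduced.

Step 13
Reactants: 20 silyl enol ether
Product: 22 3α-(tert-butyldimethylsilyloxy)-9α-hydroxy-10αH-eremophil-11-en-8-one, via silyloxy ketone 21 (not isolated)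
Conditions: mCPBA (1.05 equiv), NaHCO3, CH2Cl2, −20 °C; then 1 M HCl, THF, 0 °C
Reagents that add atoms: meta-chloroperbenzoic acid, OOC(=O)c1cccc(Cl)c1
Why: Rubottom oxidation, in which the electron-rich silyl enol ether is epoxidised in preference to the isopropenyl group and from the α-face, away from the axial C5 methyl group, so that silyl migration and hydrolysis give the equatorial 9α-hydroxy ketone.

Step 14
Reactants: 22 9α-hydroxy ketone; 23 (E)-3-methylpent-2-enoic acid
Product: 24 3α-(tert-butyldimethylsilyloxy)-9α-[(E)-3-methylpent-2-enoyloxy]-10αH-eremophil-11-en-8-one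
Conditions: EDC·HCl, DMAP (cat.), CH2Cl2, 0 °C → rt
Reagents that add atoms: none
Why: Steglich (carbodiimide/DMAP) esterification of the only free hydroxyl, mild enough to keep the E geometry of the acid and the configuration at C7 and C9.

Step 15
Reactants: 24 C9 ester
Product: 25 3α-hydroxy-9α-[(E)-3-methylpent-2-enoyloxy]-10αH-eremophil-11-en-8-one
Conditions: HF·pyridine, pyridine/THF, 0 °C → rt
Reagents that add atoms: none
Why: Fluoride cleavage of the secondary silyl ether under buffered, slightly acidic conditions that should not hydrolyse the ester, epimerise C7 or C9, or conjugate the isopropenyl ketone.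

Step 16
Reactants: 25 C3 alcohol; 26 angelic acid ((Z)-2-methylbut-2-enoic acid)
Product: 28 CNP0301161.1 (3α-angeloyloxy-9α-[(E)-3-methylpent-2-enoyloxy]-10αH-eremophil-11-en-8-one), via mixed anhydride 27 (not isolated)
Conditions: 26, 2,4,6-Cl3C6H2COCl, Et3N, toluene, rt; then 25, 75 °C
Reagents that add atoms: none
Why: Yamaguchi esterification through the mixed anhydride, the established way to acylate a hindered secondary alcohol with angelic acid without Z to E isomerisation to the tiglate.

## Compound list

1 | pent-3-yn-1-ol | CC#CCCO | starting material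
2 | 5-iodopent-2-yne | CC#CCCI | intermediate
3 | Hagemann's ester, ethyl 2-methyl-4-oxocyclohex-2-ene-1-carboxylate (racemic) | CCOC(=O)C1CCC(=O)C=C1C | starting material
4 | ethyl 2-methyl-4-oxo-3-(pent-3-yn-1-yl)cyclohex-2-ene-1-carboxylate (racemic) | CCOC(=O)C1CCC(=O)C(CCC#CC)=C1C | intermediate
5 | 2-methyl-4-oxo-3-(pent-3-yn-1-yl)cyclohex-2-ene-1-carboxylic acid (racemic) | OC(=O)C1CCC(=O)C(CCC#CC)=C1C | intermediate (not isolated)
6 | 3-methyl-2-(pent-3-yn-1-yl)cyclohex-2-en-1-one | CC#CCCC1=C(C)CCCC1=O | intermediate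
7 | (R)-3-methyl-2-(pent-3-yn-1-yl)cyclohex-2-en-1-ol | CC#CCCC1=C(C)CCC[C@H]1O | intermediate
8 | (2E,8aR)-2-ethylidene-5-methyl-3,4,6,7,8,8a-hexahydro-2H-chromene | C/C=C1\CCC2=C(C)CCC[C@H]2O1 | intermediate
9 | (1R,8aR)-1,8a-dimethyl-3,4,6,7,8,8a-hexahydronaphthalen-2(1H)-one | C1C[C@]2(C)[C@@H](C)C(=O)CCC2=CC1 | intermediate
10 | (1R,2R,8aR)-1,8a-dimethyl-1,2,3,4,6,7,8,8a-octahydronaphthalen-2-ol | C1C[C@]2(C)[C@@H](C)[C@H](O)CCC2=CC1 | intermediate
11 | tert-butyl{[(1R,2R,8aR)-1,8a-dimethyl-1,2,3,4,6,7,8,8a-octahydronaphthalen-2-yl]oxy}dimethylsilane | C1C[C@]2(C)[C@@H](C)[C@H](O[Si](C)(C)C(C)(C)C)CCC2=CC1 | intermediate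
12 | (4aR,5R,6R)-6-[(tert-butyldimethylsilyl)oxy]-4a,5-dimethyl-4,4a,5,6,7,8-hexahydronaphthalen-2(3H)-one | C1C[C@]2(C)[C@@H](C)[C@H](O[Si](C)(C)C(C)(C)C)CCC2=CC1=O | intermediate
13 | lithium cross-conjugated enolate of 12 (C7=C8–OLi) | [Li+].C=1C[C@]2(C)[C@@H](C)[C@H](O[Si](C)(C)C(C)(C)C)CCC2=CC=1[O-] | intermediate (not isolated)
14 | 3-(2-hydroxypropan-2-yl) aldol adduct of 12 (both C7 epimers) | CC(C)(O)C1C[C@]2(C)[C@@H](C)[C@H](O[Si](C)(C)C(C)(C)C)CCC2=CC1=O | intermediate (not isolated)
15 | methanesulfonate of 14 (both C7 epimers) | CC(C)(OS(C)(=O)=O)C1C[C@]2(C)[C@@H](C)[C@H](O[Si](C)(C)C(C)(C)C)CCC2=CC1=O | intermediate (not isolated)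
16 | (4aR,5R,6R)-6-[(tert-butyldimethylsilyl)oxy]-4a,5-dimethyl-3-(propan-2-ylidene)-4,4a,5,6,7,8-hexahydronaphthalen-2(3H)-one | CC(C)=C1C[C@]2(C)[C@@H](C)[C@H](O[Si](C)(C)C(C)(C)C)CCC2=CC1=O | intermediate
17 | lithium extended dienolate of 16 | [Li+].C=C(C)C=1C[C@]2(C)[C@@H](C)[C@H](O[Si](C)(C)C(C)(C)C)CCC2=CC=1[O-] | intermediate (not isolated)
18 | (3S,4aR,5R,6R)-6-[(tert-butyldimethylsilyl)oxy]-4a,5-dimethyl-3-(prop-1-en-2-yl)-4,4a,5,6,7,8-hexahydronaphthalen-2(3H)-one | C=C(C)[C@@H]1C[C@]2(C)[C@@H](C)[C@H](O[Si](C)(C)C(C)(C)C)CCC2=CC1=O | intermediate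
19 | lithium Δ8(9)-enolate (trans-decalin, 10α-H) | [Li+].C=C(C)[C@@H]1C[C@]2(C)[C@@H](C)[C@H](O[Si](C)(C)C(C)(C)C)CC[C@H]2C=C1[O-] | intermediate (not isolated)
20 | 3α-(tert-butyldimethylsilyloxy)-8-(trimethylsilyloxy)-10αH-eremophila-8,11-diene | C=C(C)[C@@H]1C[C@]2(C)[C@@H](C)[C@H](O[Si](C)(C)C(C)(C)C)CC[C@H]2C=C1O[Si](C)(C)C | intermediate
21 | 3α-(tert-butyldimethylsilyloxy)-9α-(trimethylsilyloxy)-10αH-eremophil-11-en-8-one | C=C(C)[C@@H]1C[C@]2(C)[C@@H](C)[C@H](O[Si](C)(C)C(C)(C)C)CC[C@H]2[C@H](O[Si](C)(C)C)C1=O | intermediate (not isolated)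
22 | 3α-(tert-butyldimethylsilyloxy)-9α-hydroxy-10αH-eremophil-11-en-8-one | C=C(C)[C@@H]1C[C@]2(C)[C@@H](C)[C@H](O[Si](C)(C)C(C)(C)C)CC[C@H]2[C@H](O)C1=O | intermediate
23 | (E)-3-methylpent-2-enoic acid | OC(=O)/C=C(\C)CC | starting material
24 | 3α-(tert-butyldimethylsilyloxy)-9α-[(E)-3-methylpent-2-enoyloxy]-10αH-eremophil-11-en-8-one | C=C(C)[C@@H]1C[C@]2(C)[C@@H](C)[C@H](O[Si](C)(C)C(C)(C)C)CC[C@H]2[C@H](OC(=O)/C=C(\C)CC)C1=O | intermediate
25 | 3α-hydroxy-9α-[(E)-3-methylpent-2-enoyloxy]-10αH-eremophil-11-en-8-one | C=C(C)[C@@H]1C[C@]2(C)[C@@H](C)[C@H](O)CC[C@H]2[C@H](OC(=O)/C=C(\C)CC)C1=O | intermediate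
26 | angelic acid, (Z)-2-methylbut-2-enoic acid | OC(=O)/C(C)=C\C | starting material
27 | angelic 2,4,6-trichlorobenzoic anhydride | O=C(OC(=O)/C(C)=C\C)c1c(Cl)cc(Cl)cc1Cl | intermediate (not isolated)
28 | CNP0301161.1, 3α-angeloyloxy-9α-[(E)-3-methylpent-2-enoyloxy]-10αH-eremophil-11-en-8-one (7βH) | C=C(C)[C@@H]1C[C@]2(C)[C@@H](C)[C@H](OC(=O)/C(C)=C\C)CC[C@H]2[C@H](OC(=O)/C=C(\C)CC)C1=O | target

## Step count and risks

Total step count: 16. Longest linear sequence: 16 steps (1 → 28; 15 from Hagemann's ester 3).

Steps most likely to fail: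

1. **Step 6 (Proposed new method).** The bridged boat-mode [3,3] shift may be too slow, so that ionisation of the allylic C9–O bond, a 1,3-shift or elimination to a diene takes over, or the enol ether geometry scrambles before rearrangement. The fallback uses known chemistry only, sets out from 1 and comes back at 10.
   - Na in liquid NH3 reduces 1 to (E)-pent-3-en-1-ol F1, and PPh3/CBr4 gives (E)-5-bromopent-2-ene F2.
   - Its Grignard reagent adds to 3-ethoxy-2-methylcyclohex-2-en-1-one, and acid work-up (Stork–Danheiser transposition) gives 2-methyl-3-[(E)-pent-3-en-1-yl]cyclohex-2-en-1-one F3.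
   - Shi epoxidation of the isolated olefin (fructose-derived ketone, KHSO5, K2CO3) gives the (2R,3R)-epoxy enone F4.
   - KOt-Bu in t-BuOH forms the extended dienolate, whose α-carbon (C5) opens the epoxide at C4 with inversion through a six-membered chair (C3–O and C15 equatorial). This closes ring A by the same C4–C5 bond and gives hydroxy ketone F5, with C3, C4, C5 and the Δ9(10) olefin as in 10.
   - Wolff–Kishner reduction (N2H4, KOH, diethylene glycol) removes the C6 carbonyl and gives 10, so that steps 2 to 7 are skipped.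

2. **Step 5.** Cyclisation of the hindered secondary alkoxide may stall, or geometric control may be lost (formation of, or isomerisation to, the Z enol ether), which would put C15 on the wrong side of ring A after the rearrangement. The fallback sets C4 by enolate protonation instead of by olefin geometry; it sets out from 7 and comes back at 9.
   - Anti-hydroalkoxylation with Ph3PAuCl/AgOTf gives the (Z)-enol ether F6.
   - The same thermal rearrangement then gives the 4-epi ketone F7.
   - Me3SiI/(Me3Si)2NH gives the more substituted silyl enol ether F8.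
   - MeLi regenerates the enolate, and kinetic protonation at C4 (axial, anti to the C5 methyl group) gives 9.

3. **Step 9.** Site selectivity of the hydrogen abstraction may be poor (C1 against C8) and over-oxidation may occur. The fallback places the oxygen by an ene reaction and a 1,3-transposition; it sets out from 11 and comes back at 12.
   - Singlet oxygen ene reaction (O2, tetraphenylporphyrin, hν) on the α-face, followed by reduction of the hydroperoxide with PPh3, gives the tertiary allylic alcohol F9.
   - Oxidative allylic transposition with pyridinium chlorochromate [C5H5NH][CrO3Cl] gives 12.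

## Further compounds

F1 | step 6 | (E)-pent-3-en-1-ol | C/C=C/CCO
F2 | step 6 | (E)-5-bromopent-2-ene | C/C=C/CCBr
F3 | step 6 | 2-methyl-3-[(E)-pent-3-en-1-yl]cyclohex-2-en-1-one | C/C=C/CCC1=C(C)C(=O)CCC1
F4 | step 6 | 2-methyl-3-{2-[(2R,3R)-3-methyloxiran-2-yl]ethyl}cyclohex-2-en-1-one | C[C@H]1O[C@@H]1CCC1=C(C)C(=O)CCC1
F5 | step 6 | 3α-hydroxy-4β,5β-dimethyl-11,12,13-trinoreremophil-9-en-6-one | C1C(=O)[C@]2(C)[C@@H](C)[C@H](O)CCC2=CC1
F6 | step 5 | (2Z,8aR)-2-ethylidene-5-methyl-3,4,6,7,8,8a-hexahydro-2H-chromene | C/C=C1/CCC2=C(C)CCC[C@H]2O1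
F7 | step 5 | (1S,8aR)-1,8a-dimethyl-3,4,6,7,8,8a-hexahydronaphthalen-2(1H)-one | C1C[C@]2(C)[C@H](C)C(=O)CCC2=CC1
F8 | step 5 | Δ3(4) trimethylsilyl enol ether of F7 | C1C[C@]2(C)C(C)=C(O[Si](C)(C)C)CCC2=CC1
F9 | step 9 | 3α-(tert-butyldimethylsilyloxy)-10α-hydroxy-11,12,13-trinoreremophil-8-ene | C1C[C@]2(C)[C@@H](C)[C@H](O[Si](C)(C)C(C)(C)C)CC[C@@]2(O)C=C1
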